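Both trimethylcyclohexene end rings are traced to one racemic cycloadduct. In the β ring, C2–C3(O)–C4–C5(CH3) is the retron of a 2-silyloxy-1,3-pentadiene and C1(CH3)2–C6–C7 that of 3-methylbut-2-enenitrile; their Diels–Alder union forms C1–C2 and C5–C6 at once, with the oxygen at C3 and a nitrile as C7. Dehydrosilylation and a reagent-controlled ketone reduction sort the racemate into two diastereomers: one is conjugated to the β ring and grown into a C15 phosphonium salt, the other becomes the ε ring carrying a butenolide, which is condensed with a C10 dialdehyde; a final Wittig reaction joins the halves.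

Key step: step 2

Remark: carotenoid numbering is used for the target (β ring C1–C6, with C1 the gem-dimethyl carbon and C6 the chain-bearing carbon; primed numbers for the ε half). Compound 4 is used as its mixture of racemic diastereomers. The carbinol configuration expected in step 4 rests on the usual oxazaborolidine model (alkene side of the enone as the large group) and is to be confirmed on 6 and 7.

Step 1
Reactants: 1 (E)-pent-3-en-2-one
Product: 2 (E)-2-(tert-butyldimethylsilyloxy)penta-1,3-diene
Conditions: TBSOTf, Et3N, CH2Cl2, 0 °C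
Reagents that add atoms: tert-butyldimethylsilyl trifluoromethanesulfonate, CC(C)(C)[Si](C)(C)OS(=O)(=O)C(F)(F)F
Why: Silyl enol ether formation by soft enolisation at the α'-methyl group should give the cross-conjugated 2-silyloxydiene and leave the E-propenyl unit intact; no stereocentre is formed.

Step 2
Reactants: 2 (E)-2-(tert-butyldimethylsilyloxy)penta-1,3-diene; 3 3-methylbut-2-enenitrile
Product: 4 rac-4-(tert-butyldimethylsilyloxy)-2,6,6-trimethylcyclohex-3-ene-1-carbonitrile (mixture of 1,2-cis and 1,2-trans racemates)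
Conditions: AlBr3/AlMe3 (10:1, 0.3 equiv), toluene/CH2Cl2, −20 °C to rt
Reagents that add atoms: none
Why: The nitrile, N-complexed to the aluminium Lewis acid, should react with the electron-rich diene in a normal-demand, strongly asynchronous [4+2] cycloaddition (in the limit a Mukaiyama–Michael addition followed by ring closure of the metallated keteniminate onto the silyl oxocarbenium ion). The closest known reaction types are the aluminium-halide-promoted Diels–Alder reactions of 2-silyloxydienes and of 1,3-pentadiene with β,β-dimethyl-substituted enones. The cyclohexene ring is closed by a suprafacial [4π+2π] cycloaddition, which in the stepwise limit is a Michael addition followed by a 6-endo-trig closure. Two stereocentres (C-1 and C-2 of 4) arise as a racemic mixture of relative configurations without control, which is intended: C-2 is planarised in step 3 and the racemic C-1 is sorted in step 4. The step needs regioselectivity, secured because the silyloxy group makes the CH2 terminus of the diene its nucleophilic end and the nitrile makes the C(CH3)2 carbon the electrophilic end (the "para" preference of the 2-oxy group and the "ortho" preference of the 4-methyl group reinforce each other); it also needs cycloaddition to outrun desilylation of the diene, for which AlMe3 is present as a proton scavenger. The end-on bound nitrile is the smallest activating group available, which keeps bond formation at the crowded quaternary carbon feasible.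

Step 3
Reactants: 4 rac-4-(tert-butyldimethylsilyloxy)-2,6,6-trimethylcyclohex-3-ene-1-carbonitrile
Product: 5 rac-2,6,6-trimethyl-4-oxocyclohex-2-ene-1-carbonitrile
Conditions: Pd(OAc)2 (10 mol %), O2 (1 atm), DMSO, 40 °C
Reagents that add atoms: none
Why: Saegusa–Ito oxidation: the oxa-π-allyl complex of divalent palladium formed from the silyl enol ether can lose a β-hydrogen only from the methyl-bearing C-2, so the enone double bond should be placed regiospecifically at C2=C3 and that stereocentre is erased.

Step 4
Reactants: 5 rac-2,6,6-trimethyl-4-oxocyclohex-2-ene-1-carbonitrile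
Product: 6 (1S,4S)-4-hydroxy-2,6,6-trimethylcyclohex-2-ene-1-carbonitrile (1,4-trans) and 7 (1R,4S)-4-hydroxy-2,6,6-trimethylcyclohex-2-ene-1-carbonitrile (1,4-cis), separated by chromatography
Conditions: (R)-2-methyl-CBS-oxazaborolidine (0.2 equiv), catecholborane, toluene, −78 °C; MeOH quench, aqueous NaHCO3
Reagents that add atoms: none
Why: CBS reduction under reagent control: with the enone double bond as the large group the (R)-oxazaborolidine should deliver hydride to the same carbonyl face of both enantiomers of 5, setting C-4 as S and thereby turning the racemic C-1 centre into two separable diastereomers, trans-6 for the β ring and cis-7 for the ε ring.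

Step 5
Reactants: 6 (1S,4S)-4-hydroxy-2,6,6-trimethylcyclohex-2-ene-1-carbonitrile
Product: 8 (4R)-4-hydroxy-2,6,6-trimethylcyclohex-1-ene-1-carbonitrile
Conditions: t-BuOK (0.3 equiv), t-BuOH, 50 °C
Reagents that add atoms: none
Why: Base-mediated prototropic double-bond migration (deprotonation at the allylic α-cyano carbon, reprotonation at the γ-carbon) should move the ring alkene into conjugation with the nitrile, as in the known base-induced ε-to-β end-group isomerisation of 3-hydroxy carotenoid rings; C-1 is planarised and the carbinol centre is untouched, its descriptor changing from S to R only because the two ring branches exchange priority.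

Step 6
Reactants: 8 (4R)-4-hydroxy-2,6,6-trimethylcyclohex-1-ene-1-carbonitrile
Product: 10 (4R)-4-hydroxy-2,6,6-trimethylcyclohex-1-ene-1-carbaldehyde, via aluminium aldiminate 9 (not isolated)
Conditions: i-Bu2AlH (2.5 equiv), CH2Cl2, −78 °C; then aqueous tartaric acid, 0 °C
Reagents that add atoms: water, O
Why: Partial reduction of the nitrile (hydroalumination stops at the N-aluminio aldimine, which is hydrolysed on work-up) should give the conjugated aldehyde; no stereocentre is formed.

Step 7
Reactants: 10 (4R)-4-hydroxy-2,6,6-trimethylcyclohex-1-ene-1-carbaldehyde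
Product: 11 (3E)-4-[(4R)-4-hydroxy-2,6,6-trimethylcyclohex-1-en-1-yl]but-3-en-2-one
Conditions: (MeO)2P(O)CH2C(O)CH3, NaH, THF, 0 °C to rt
Reagents that add atoms: dimethyl (2-oxopropyl)phosphonate, COP(=O)(CC(C)=O)OC
Why: Horner–Wadsworth–Emmons olefination with a stabilised keto-phosphonate anion should give the E-enone, and the weakly basic anion avoids the vinylogous β-elimination of the ring hydroxyl that hydroxide-mediated aldol conditions could trigger.

Step 8
Reactants: 11 (3E)-4-[(4R)-4-hydroxy-2,6,6-trimethylcyclohex-1-en-1-yl]but-3-en-2-one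
Product: 12 (1R)-4-[(1E)-3-hydroxy-3-methylpenta-1,4-dien-1-yl]-3,5,5-trimethylcyclohex-3-en-1-ol (both epimers at the tertiary carbinol)
Conditions: CH2=CHMgBr (2.5 equiv), THF, −20 to 0 °C; aqueous NH4Cl
Reagents that add atoms: vinylmagnesium bromide, C=C[Mg]Br
Why: Grignard 1,2-addition to the ketone (the β-carbon is shielded by the trimethylcyclohexenyl group) should give the tertiary bis-allylic alcohol as an epimer mixture, which is irrelevant because this centre is ionised in step 9.

Step 9
Reactants: 12 (1R)-4-[(1E)-3-hydroxy-3-methylpenta-1,4-dien-1-yl]-3,5,5-trimethylcyclohex-3-en-1-ol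
Product: 13 [(2E,4E)-5-[(4R)-4-hydroxy-2,6,6-trimethylcyclohex-1-en-1-yl]-3-methylpenta-2,4-dien-1-yl]triphenylphosphonium bromide
Conditions: PPh3·HBr, MeOH, rt
Reagents that add atoms: triphenylphosphine hydrobromide, Br.c1ccc(cc1)P(c1ccccc1)c1ccccc1
Why: Acid-promoted ionisation of the tertiary bis-allylic alcohol and capture of the pentadienyl cation by triphenylphosphine at the unhindered terminus (allylic transposition, SN1') should give the conjugated (2E,4E) phosphonium salt, purified by crystallisation; the ring carbinol is not allylic and is untouched.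

Step 10
Reactants: 7 (1R,4S)-4-hydroxy-2,6,6-trimethylcyclohex-2-ene-1-carbonitrile
Product: 14 (1R,4R)-4-cyano-3,5,5-trimethylcyclohex-2-en-1-yl acetate (1,4-trans)
Conditions: PPh3, DIAD, AcOH, THF, 0 °C to rt
Reagents that add atoms: acetic acid, CC(=O)O
Why: Mitsunobu esterification proceeds by SN2 displacement of the oxyphosphonium ion with inversion, converting the (S) carbinol of 7 into the (R) acetate with the 1,4-trans relationship of the ε ring; the SN2' path would have to attack the fully substituted alkene carbon and is disfavoured.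

Step 11
Reactants: 14 (1R,4R)-4-cyano-3,5,5-trimethylcyclohex-2-en-1-yl acetate
Product: 16 (1R,4R)-4-hydroxy-2,6,6-trimethylcyclohex-2-ene-1-carbaldehyde, via aluminium aldiminate 15 (not isolated)
Conditions: i-Bu2AlH (3.5 equiv), CH2Cl2, −78 °C; then aqueous tartaric acid, 0 °C
Reagents that add atoms: water, O
Why: Partial reduction of the nitrile with concurrent reductive cleavage of the acetate; the aldiminate is hydrolysed cold and weakly acidic so that the α-stereocentre of the β,γ-unsaturated aldehyde should be kept.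

Step 12
Reactants: 16 (1R,4R)-4-hydroxy-2,6,6-trimethylcyclohex-2-ene-1-carbaldehyde
Product: 17 (1R,4R)-4-ethenyl-3,5,5-trimethylcyclohex-2-en-1-ol
Conditions: Ph3PCH3Br, KN(SiMe3)2, THF, 0 °C; then 16, −78 to 0 °C
Reagents that add atoms: methyltriphenylphosphonium bromide, C[P+](c1ccccc1)(c1ccccc1)c1ccccc1.[Br-]
Why: Wittig methylenation with salt-free methylenetriphenylphosphorane at low temperature should add to the aldehyde faster than it enolises it, so the ring stereocentres are retained and no new one is formed.

Step 13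
Reactants: 17 (1R,4R)-4-ethenyl-3,5,5-trimethylcyclohex-2-en-1-ol; 18 3-bromofuran-2(5H)-one
Product: 20 3-{2-[(1R,4R)-4-hydroxy-2,6,6-trimethylcyclohex-2-en-1-yl]ethyl}furan-2(5H)-one, via B-alkyl-9-BBN adduct 19 (not isolated)
Conditions: 9-BBN (2.2 equiv), THF, rt; then 18, PdCl2(dppf) (5 mol %), AsPh3, K3PO4 (aq), DMF, rt
Reagents that add atoms: none
Why: Hydroboration with 9-BBN takes place only at the monosubstituted alkene with anti-Markovnikov regiochemistry, and the B-alkyl borane is then coupled with the α-bromobutenolide in a B-alkyl Suzuki–Miyaura reaction (oxidative addition of zerovalent palladium into the C–Br bond, transmetallation, reductive elimination); no stereocentre is formed.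

Step 14
Reactants: 20 3-{2-[(1R,4R)-4-hydroxy-2,6,6-trimethylcyclohex-2-en-1-yl]ethyl}furan-2(5H)-one; 21 (2E,4E,6E)-2,7-dimethylocta-2,4,6-trienedial
Product: 25 (2E,4E,6E)-8-[(2Z)-4-{2-[(1R,4R)-4-hydroxy-2,6,6-trimethylcyclohex-2-en-1-yl]ethyl}-5-oxofuran-2(5H)-ylidene]-2,7-dimethylocta-2,4,6-trienal, via silyloxyfuran 22 (not isolated), via silylated aldol adduct 23 (not isolated), via trimethylsilyl ether 24 (not isolated)
Conditions: TMSOTf (2.5 equiv), Et3N, 21 (4 equiv), CH2Cl2, −78 to 0 °C; then DBU, rt; then aqueous citric acid/THF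
Reagents that add atoms: none
Why: One-pot vinylogous Mukaiyama aldol–elimination: the butenolide is converted in situ into its 2-silyloxyfuran, which adds through C-5 to one formyl group of the dialdehyde used in excess, and base-induced E1cB loss of silanolate should give the thermodynamically preferred Z-ylidene butenolide (chain syn to the ring oxygen), the two transient stereocentres being destroyed; the ring silyl ether is cleaved on acidic work-up.

Step 15
Reactants: 13 [(2E,4E)-5-[(4R)-4-hydroxy-2,6,6-trimethylcyclohex-1-en-1-yl]-3-methylpenta-2,4-dien-1-yl]triphenylphosphonium bromide; 25 (2E,4E,6E)-8-[(2Z)-4-{2-[(1R,4R)-4-hydroxy-2,6,6-trimethylcyclohex-2-en-1-yl]ethyl}-5-oxofuran-2(5H)-ylidene]-2,7-dimethylocta-2,4,6-trienal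
Product: 27 CNP0242041.1, (3R,3'R,6'R)-3,3'-dihydroxy-7',8'-dihydro-β,ε-caroten-19',11'-olide with the (Z)-ylidene lactone and an all-E polyene, via phosphorus ylide 26 (not isolated)
Conditions: 1,2-epoxybutane, EtOH, 70 °C; then heptane, 90 °C, crystallisation
Reagents that add atoms: none
Why: Wittig olefination under neutral, epoxide-buffered conditions (bromide opens the epoxide and the resulting alkoxide generates the ylide) should tolerate the ylidene lactone and both free hydroxyls; the semi-stabilised ylide gives the new C11=C12 bond as an E/Z mixture that is equilibrated thermally to the all-E polyene, the lactone ylidene bond staying Z as its more stable form.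

Compound list
1 | (E)-pent-3-en-2-one | C/C=C/C(C)=O | starting material
2 | (E)-2-(tert-butyldimethylsilyloxy)penta-1,3-diene | C=C(O[Si](C)(C)C(C)(C)C)/C=C/C | intermediate
3 | 3-methylbut-2-enenitrile | CC(C)=CC#N | starting material
4 | rac-4-(tert-butyldimethylsilyloxy)-2,6,6-trimethylcyclohex-3-ene-1-carbonitrile (both relative configurations) | CC1C=C(O[Si](C)(C)C(C)(C)C)CC(C)(C)C1C#N | intermediate
5 | rac-2,6,6-trimethyl-4-oxocyclohex-2-ene-1-carbonitrile | CC1=CC(=O)CC(C)(C)C1C#N | intermediate
6 | (1S,4S)-4-hydroxy-2,6,6-trimethylcyclohex-2-ene-1-carbonitrile (trans) | CC1=C[C@@H](O)CC(C)(C)[C@@H]1C#N | intermediate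
7 | (1R,4S)-4-hydroxy-2,6,6-trimethylcyclohex-2-ene-1-carbonitrile (cis) | CC1=C[C@@H](O)CC(C)(C)[C@H]1C#N | intermediate
8 | (4R)-4-hydroxy-2,6,6-trimethylcyclohex-1-ene-1-carbonitrile | N#CC1=C(C)C[C@@H](O)CC1(C)C | intermediate
9 | N-(diisobutylaluminio)aldimine of 10 with the ring oxygen bound to a second diisobutylaluminium group | CC(C)C[Al](CC(C)C)N=CC1=C(C)C[C@@H](O[Al](CC(C)C)CC(C)C)CC1(C)C | intermediate
10 | (4R)-4-hydroxy-2,6,6-trimethylcyclohex-1-ene-1-carbaldehyde | O=CC1=C(C)C[C@@H](O)CC1(C)C | intermediate
11 | (3E)-4-[(4R)-4-hydroxy-2,6,6-trimethylcyclohex-1-en-1-yl]but-3-en-2-one | CC(=O)/C=C/C1=C(C)C[C@@H](O)CC1(C)C | intermediate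
12 | (1R)-4-[(1E)-3-hydroxy-3-methylpenta-1,4-dien-1-yl]-3,5,5-trimethylcyclohex-3-en-1-ol (epimers at the tertiary carbinol) | C=CC(C)(O)/C=C/C1=C(C)C[C@@H](O)CC1(C)C | intermediate
13 | [(2E,4E)-5-[(4R)-4-hydroxy-2,6,6-trimethylcyclohex-1-en-1-yl]-3-methylpenta-2,4-dien-1-yl]triphenylphosphonium bromide | c1ccccc1[P+](c1ccccc1)(c1ccccc1)C/C=C(C)/C=C/C1=C(C)C[C@@H](O)CC1(C)C.[Br-] | intermediate
14 | (1R,4R)-4-cyano-3,5,5-trimethylcyclohex-2-en-1-yl acetate | CC1=C[C@H](OC(C)=O)CC(C)(C)[C@H]1C#N | intermediate
15 | N-(diisobutylaluminio)aldimine of 16 with the ring oxygen bound to a second diisobutylaluminium group | CC1=C[C@H](O[Al](CC(C)C)CC(C)C)CC(C)(C)[C@H]1C=N[Al](CC(C)C)CC(C)C | intermediate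
16 | (1R,4R)-4-hydroxy-2,6,6-trimethylcyclohex-2-ene-1-carbaldehyde | CC1=C[C@H](O)CC(C)(C)[C@H]1C=O | intermediate
17 | (1R,4R)-4-ethenyl-3,5,5-trimethylcyclohex-2-en-1-ol | CC1=C[C@H](O)CC(C)(C)[C@H]1C=C | intermediate
18 | 3-bromofuran-2(5H)-one | O=C1OCC=C1Br | starting material
19 | 9-{2-[(1R,4R)-4-(9-borabicyclo[3.3.1]nonan-9-yloxy)-2,6,6-trimethylcyclohex-2-en-1-yl]ethyl}-9-borabicyclo[3.3.1]nonane | CC1=C[C@H](OB2C3CCCC2CCC3)CC(C)(C)[C@H]1CCB1C2CCCC1CCC2 | intermediate
20 | 3-{2-[(1R,4R)-4-hydroxy-2,6,6-trimethylcyclohex-2-en-1-yl]ethyl}furan-2(5H)-one | CC1=C[C@H](O)CC(C)(C)[C@H]1CCC1=CCOC1=O | intermediate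
21 | (2E,4E,6E)-2,7-dimethylocta-2,4,6-trienedial | O=C/C(C)=C/C=C/C=C(C)/C=O | starting material
22 | 2-(trimethylsilyloxy)furan of 20 with the ring hydroxyl as trimethylsilyl ether | CC1=C[C@H](O[Si](C)(C)C)CC(C)(C)[C@H]1CCc1ccoc1O[Si](C)(C)C | intermediate
23 | 5-(1-trimethylsilyloxy-7-formyl-2-methylocta-2,4,6-trienyl) adduct of the butenolide, ring hydroxyl as trimethylsilyl ether (diastereomer mixture at the two new centres) | CC1=C[C@H](O[Si](C)(C)C)CC(C)(C)[C@H]1CCC1=CC(OC1=O)C(O[Si](C)(C)C)/C(C)=C/C=C/C=C(C)/C=O | intermediate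
24 | trimethylsilyl ether of 25 | CC1=C[C@H](O[Si](C)(C)C)CC(C)(C)[C@H]1CCC1=C/C(=C/C(C)=C/C=C/C=C(C)/C=O)OC1=O | intermediate
25 | (2E,4E,6E)-8-[(2Z)-4-{2-[(1R,4R)-4-hydroxy-2,6,6-trimethylcyclohex-2-en-1-yl]ethyl}-5-oxofuran-2(5H)-ylidene]-2,7-dimethylocta-2,4,6-trienal | CC1=C[C@H](O)CC(C)(C)[C@H]1CCC1=C/C(=C/C(C)=C/C=C/C=C(C)/C=O)OC1=O | intermediate
26 | triphenylphosphonium ylide of 13 | c1ccccc1P(c1ccccc1)(c1ccccc1)=C/C=C(C)/C=C/C1=C(C)C[C@@H](O)CC1(C)C | intermediate
27 | CNP0242041.1, (3R,3'R,6'R)-3,3'-dihydroxy-7',8'-dihydro-β,ε-caroten-19',11'-olide | CC1=C[C@H](O)CC(C)(C)[C@H]1CCC1=C/C(=C/C(C)=C/C=C/C=C(C)/C=C/C=C(C)/C=C/C2=C(C)C[C@@H](O)CC2(C)C)OC1=O | target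

Total step count: 15.
Longest linear sequence: 10 steps (steps 1–4, 5–9 and 15; equally steps 1–4, 10–14 and 15).

Steps most likely to fail

Step 2. The doubly β-methylated nitrile may be too unreactive, so that Lewis-acid-induced desilylation and oligomerisation of the diene outrun the cycloaddition. The fallback sets out from 2 and forms the same two ring bonds by an uncatalysed thermal Diels–Alder reaction (toluene, 110 °C) with the doubly activated ethyl 2-cyano-3-methylbut-2-enoate, giving ethyl 4-(tert-butyldimethylsilyloxy)-1-cyano-2,6,6-trimethylcyclohex-3-ene-1-carboxylate F1. Saegusa–Ito oxidation under the conditions of step 3 gives ethyl 1-cyano-2,6,6-trimethyl-4-oxocyclohex-2-ene-1-carboxylate F2, and Krapcho dealkoxycarbonylation (LiCl, wet DMSO, 140 °C) removes the auxiliary ester and comes back to the route at 5.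

Step 14. The condensation may run on at both formyl groups of the dialdehyde, the E1cB elimination may lose geometric control at the ylidene bond, or the trienal may degrade under the silyl triflate. The fallback inverts the order of the two couplings and carries out the condensation stepwise on a mono-aldehyde; it sets out from 13, 20 and 21. Wittig reaction of 13 with an excess of 21 (conditions of step 15) gives (2E,4E,6E,8E,10E,12E)-13-[(4R)-4-hydroxy-2,6,6-trimethylcyclohex-1-en-1-yl]-2,7,11-trimethyltrideca-2,4,6,8,10,12-hexaenal F6, which is silylated (TBSCl, imidazole, DMF) to its tert-butyldimethylsilyl ether F7. Separately, 20 is converted with TBSOTf/Et3N into the isolable bis-silylated 2-(tert-butyldimethylsilyloxy)furan F8. A BF3·OEt2-mediated vinylogous Mukaiyama aldol of F8 with F7 (CH2Cl2, −78 °C) gives the γ-(α-hydroxyalkyl)butenolide F9, which is dehydrated by Mitsunobu-type anti-elimination (PPh3, DEAD) to the bis(tert-butyldimethylsilyl) ether of the target F10. HF·pyridine in THF/pyridine then comes back to the route at 27.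

Step 4. A mismatched pairing of the catalyst with one enantiomer of 5 may let substrate bias compete with reagent control, so that each diastereomer is contaminated by the enantiomer of the other stream and enantiomeric purity is eroded. The fallback sets out from 5 and replaces reagent control by diastereoselection plus enzymatic resolution. Luche reduction (NaBH4, CeCl3·7H2O, MeOH, −78 °C) gives the racemic alcohols; chromatography separates the trans racemate, 6 together with (1R,4R)-4-hydroxy-2,6,6-trimethylcyclohex-2-ene-1-carbonitrile F3, from the cis racemate, 7 together with (1S,4R)-4-hydroxy-2,6,6-trimethylcyclohex-2-ene-1-carbonitrile F5, which is returned to 5 by MnO2 oxidation. Lipase-catalysed acetylation of the trans racemate (Burkholderia cepacia lipase, vinyl acetate, t-BuOMe) is expected to acylate the (4S) enantiomer 6 to (1S,4S)-4-cyano-3,5,5-trimethylcyclohex-2-en-1-yl acetate F4 and to leave F3. F4 with NaOMe in MeOH (acetate methanolysis and double-bond migration in one operation) comes back to the route at 8, and F3 is reduced under the conditions of step 11 directly to 16, so that steps 5 and 10 are not needed. Should the enzyme prefer the other enantiomer, the acetate formed is 14 and the remaining alcohol is 6, which re-enter at steps 11 and 5.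

Further compounds
F1 | step 2 | ethyl 4-(tert-butyldimethylsilyloxy)-1-cyano-2,6,6-trimethylcyclohex-3-ene-1-carboxylate (racemic) | CCOC(=O)C1(C#N)C(C)C=C(O[Si](C)(C)C(C)(C)C)CC1(C)C
F2 | step 2 | ethyl 1-cyano-2,6,6-trimethyl-4-oxocyclohex-2-ene-1-carboxylate (racemic) | CCOC(=O)C1(C#N)C(C)=CC(=O)CC1(C)C
F3 | step 4 | (1R,4R)-4-hydroxy-2,6,6-trimethylcyclohex-2-ene-1-carbonitrile | CC1=C[C@H](O)CC(C)(C)[C@H]1C#N
F4 | step 4 | (1S,4S)-4-cyano-3,5,5-trimethylcyclohex-2-en-1-yl acetate | CC1=C[C@@H](OC(C)=O)CC(C)(C)[C@@H]1C#N
F5 | step 4 | (1S,4R)-4-hydroxy-2,6,6-trimethylcyclohex-2-ene-1-carbonitrile | CC1=C[C@H](O)CC(C)(C)[C@@H]1C#N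
F6 | step 14 | (2E,4E,6E,8E,10E,12E)-13-[(4R)-4-hydroxy-2,6,6-trimethylcyclohex-1-en-1-yl]-2,7,11-trimethyltrideca-2,4,6,8,10,12-hexaenal | O=C/C(C)=C/C=C/C=C(C)/C=C/C=C(C)/C=C/C1=C(C)C[C@@H](O)CC1(C)C
F7 | step 14 | tert-butyldimethylsilyl ether of F6 | O=C/C(C)=C/C=C/C=C(C)/C=C/C=C(C)/C=C/C1=C(C)C[C@@H](O[Si](C)(C)C(C)(C)C)CC1(C)C
F8 | step 14 | 2-(tert-butyldimethylsilyloxy)furan of 20 with the ring hydroxyl as tert-butyldimethylsilyl ether | CC1=C[C@H](O[Si](C)(C)C(C)(C)C)CC(C)(C)[C@H]1CCc1ccoc1O[Si](C)(C)C(C)(C)C
F9 | step 14 | γ-(α-hydroxyalkyl)butenolide from F8 and F7 (diastereomer mixture at the two new centres) | CC1=C[C@H](O[Si](C)(C)C(C)(C)C)CC(C)(C)[C@H]1CCC1=CC(OC1=O)C(O)/C(C)=C/C=C/C=C(C)/C=C/C=C(C)/C=C/C1=C(C)C[C@@H](O[Si](C)(C)C(C)(C)C)CC1(C)C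
F10 | step 14 | bis(tert-butyldimethylsilyl) ether of 27 | CC1=C[C@H](O[Si](C)(C)C(C)(C)C)CC(C)(C)[C@H]1CCC1=C/C(=C/C(C)=C/C=C/C=C(C)/C=C/C=C(C)/C=C/C2=C(C)C[C@@H](O[Si](C)(C)C(C)(C)C)CC2(C)C)OC1=O
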